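The pyranone ring (ring C) is disconnected at O1–C2 and C4–C4a into a protected 2-hydroxy-6-methoxycinnamoyl unit and 4,5,6-trimethoxybenzene-1,3-diol. The key step exploits ring A: C4a is its only unsubstituted carbon and lies between two oxygens (O1 on C8a and the C5 hydroxyl) that are equivalent in the free diol. Irradiation of the mono-cinnamate ester of this diol moves the acyl group from oxygen to C4a (photo-Fries rearrangement); the phenol set free then adds to C2 of the enone and closes ring C in the same flask. The racemic flavanone is resolved by catalytic transfer hydrogenation, and neutral hydrogenolysis frees the ring B phenol.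

Key step: step 6

Remark: C2 carries a 2,6-dioxygenated aryl group and would ionise too easily for a stereospecific substitution, so it is formed racemic in the key step and the 2S enantiomer is then selected catalytically; 1 and 6 are taken as commercial.

Step 1
Reactants: 1 1,2,3-trimethoxybenzene
Product: 3 1,5-dibromo-2,3,4-trimethoxybenzene, via 1-bromo-2,3,4-trimethoxybenzene 2 (not isolated)
Conditions: NBS (2.1 equiv), MeCN, 0 °C to rt
Reagents that add atoms: N-bromosuccinimide, O=C1CCC(=O)N1Br
Why: Electrophilic aromatic bromination; each brominated position is ortho to one outer methoxy group and para to the other, whereas the carbon between them is para only to the twisted central methoxy group and should stay free.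

Step 2
Reactants: 3 1,5-dibromo-2,3,4-trimethoxybenzene
Product: 5 4,5,6-trimethoxybenzene-1,3-diol, via 5-bromo-2,3,4-trimethoxyphenol 4 (not isolated)
Conditions: Pd2(dba)3 (2 mol %), tBuXPhos (8 mol %), KOH (6 equiv), 1,4-dioxane/H2O, 100 °C, argon; then aq HCl
Reagents that add atoms: potassium hydroxide, [K+].[OH-]
Why: Palladium-catalysed C–O cross-coupling of aryl bromides with hydroxide, in which the bulky biaryl phosphine should allow both electron-rich, ortho-methoxy C–Br bonds to be hydroxylated; air is excluded because the diolate is easily oxidised.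

Step 3
Reactants: 6 2-hydroxy-6-methoxybenzaldehyde
Product: 7 2-(benzyloxy)-6-methoxybenzaldehyde
Conditions: BnBr, K2CO3, DMF, 50 °C
Reagents that add atoms: benzyl bromide, BrCc1ccccc1
Why: Williamson ether synthesis; the benzyl ether masks the ring B phenol through all later steps and can be removed without acid or base.

Step 4
Reactants: 7 2-(benzyloxy)-6-methoxybenzaldehyde
Product: 9 (E)-3-[2-(benzyloxy)-6-methoxyphenyl]prop-2-enoic acid, via arylidenemalonic acid 8 (not isolated)
Conditions: malonic acid, pyridine, piperidine (cat.), 100 °C; then aq HCl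
Reagents that add atoms: malonic acid, OC(=O)CC(=O)O
Why: Knoevenagel–Doebner condensation; decarboxylation of 8 in hot pyridine should give the thermodynamically preferred E acid.

Step 5
Reactants: 5 4,5,6-trimethoxybenzene-1,3-diol (3 equiv); 9 (E)-3-[2-(benzyloxy)-6-methoxyphenyl]prop-2-enoic acid
Product: 10 5-hydroxy-2,3,4-trimethoxyphenyl (E)-3-[2-(benzyloxy)-6-methoxyphenyl]prop-2-enoate
Conditions: DCC, DMAP (cat.), CH2Cl2/THF, 0 °C to rt; excess 5 recovered
Reagents that add atoms: none
Why: Steglich esterification; the two hydroxyls of 5 are equivalent, so only mono- against bis-acylation has to be controlled, and the excess of diol should favour the mono-ester.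

Step 6
Reactants: 10 5-hydroxy-2,3,4-trimethoxyphenyl (E)-3-[2-(benzyloxy)-6-methoxyphenyl]prop-2-enoate
Product: 12 rac-2-[2-(benzyloxy)-6-methoxyphenyl]-5-hydroxy-6,7,8-trimethoxy-2,3-dihydro-4H-chromen-4-one, via 2',6'-dihydroxychalcone 11 (not isolated)
Conditions: hν (300 nm), degassed MeCN (5 mM), rt; then Et3N (0.5 equiv), 40 °C, same flask
Reagents that add atoms: none
Why: Excitation of the aryl ester cleaves the aryl O–acyl bond to a solvent-caged aryloxyl/cinnamoyl radical pair that recombines at the only unsubstituted ortho carbon, and tautomerisation of the dienone gives chalcone 11 with the new C4–C4a bond (photo-Fries rearrangement). The phenol oxygen that had carried the acyl group then adds to the enone β-carbon under amine catalysis, an intramolecular oxa-Michael addition that closes ring C in the 6-endo-trig mode and forms the O1–C2 bond. The closest known reaction type is the photo-Fries rearrangement of aryl cinnamates and other aryl enoates to 2'-hydroxy enones with closure to chroman-4-ones. C2 is created without control, so 12 is racemic and the S enantiomer is selected in step 7. The step needs acyl migration to a single carbon and a single mode of closure: the other ortho position and the para position of the ester carry methoxy groups, the two hydroxyls flanking the new ketone are equivalent so either gives the same flavanone, and the ring B benzyl ether prevents lactonisation to a coumarin or benzopyrylium formation. High dilution should suppress [2+2] dimerisation of the cinnamate.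

Step 7
Reactants: 12 rac-2-[2-(benzyloxy)-6-methoxyphenyl]-5-hydroxy-6,7,8-trimethoxy-2,3-dihydro-4H-chromen-4-one
Product: 13 (2S)-2-[2-(benzyloxy)-6-methoxyphenyl]-5-hydroxy-6,7,8-trimethoxy-2,3-dihydro-4H-chromen-4-one
Conditions: Cp*RhCl[(R,R)-TsDPEN] (1 mol %), HCO2H/Et3N 5:2, EtOAc, rt, stopped at about 55% conversion; chromatography
Reagents that add atoms: none
Why: Kinetic resolution by asymmetric transfer hydrogenation (Noyori type): the (R,R) catalyst delivers hydride to the C4 carbonyl face that leads to the 4R carbinol and should do so fast only for the 2R ketone, where that face is anti to the C2 aryl group, giving the cis-(2R,4R)-flavan-4-ol, so the 2S ketone is left behind and its enantiomeric purity should rise as conversion passes one half.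

Step 8
Reactants: 13 (2S)-2-[2-(benzyloxy)-6-methoxyphenyl]-5-hydroxy-6,7,8-trimethoxy-2,3-dihydro-4H-chromen-4-one
Product: 14 (2S)-5-hydroxy-2-(2-hydroxy-6-methoxyphenyl)-6,7,8-trimethoxy-2,3-dihydro-4H-chromen-4-one (target)
Conditions: H2 (1 atm), Pd/C (10% Pd), EtOAc, rt; filtration and evaporation without base
Reagents that add atoms: none
Why: Hydrogenolysis of the benzyl aryl ether over palladium; the neutral medium avoids phenoxide- or acid-triggered opening of ring C at O1–C2, so the C2 configuration should be retained.

Compound list
1 | 1,2,3-trimethoxybenzene | COc1cccc(OC)c1OC | starting material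
2 | 1-bromo-2,3,4-trimethoxybenzene | COc1ccc(Br)c(OC)c1OC | intermediate
3 | 1,5-dibromo-2,3,4-trimethoxybenzene | COc1c(Br)cc(Br)c(OC)c1OC | intermediate
4 | 5-bromo-2,3,4-trimethoxyphenol | COc1c(Br)cc(O)c(OC)c1OC | intermediate
5 | 4,5,6-trimethoxybenzene-1,3-diol | COc1c(O)cc(O)c(OC)c1OC | intermediate
6 | 2-hydroxy-6-methoxybenzaldehyde | COc1cccc(O)c1C=O | starting material
7 | 2-(benzyloxy)-6-methoxybenzaldehyde | COc1cccc(OCc2ccccc2)c1C=O | intermediate
8 | 2-{[2-(benzyloxy)-6-methoxyphenyl]methylidene}propanedioic acid | COc1cccc(OCc2ccccc2)c1C=C(C(=O)O)C(=O)O | intermediate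
9 | (E)-3-[2-(benzyloxy)-6-methoxyphenyl]prop-2-enoic acid | COc1cccc(OCc2ccccc2)c1/C=C/C(=O)O | intermediate
10 | 5-hydroxy-2,3,4-trimethoxyphenyl (E)-3-[2-(benzyloxy)-6-methoxyphenyl]prop-2-enoate | COc1cccc(OCc2ccccc2)c1/C=C/C(=O)Oc1cc(O)c(OC)c(OC)c1OC | intermediate
11 | (E)-3-[2-(benzyloxy)-6-methoxyphenyl]-1-(2,6-dihydroxy-3,4,5-trimethoxyphenyl)prop-2-en-1-one | COc1cccc(OCc2ccccc2)c1/C=C/C(=O)c1c(O)c(OC)c(OC)c(OC)c1O | intermediate
12 | rac-2-[2-(benzyloxy)-6-methoxyphenyl]-5-hydroxy-6,7,8-trimethoxy-2,3-dihydro-4H-chromen-4-one | COc1cccc(OCc2ccccc2)c1C1CC(=O)c2c(O)c(OC)c(OC)c(OC)c2O1 | intermediate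
13 | (2S)-2-[2-(benzyloxy)-6-methoxyphenyl]-5-hydroxy-6,7,8-trimethoxy-2,3-dihydro-4H-chromen-4-one | COc1cccc(OCc2ccccc2)c1[C@@H]1CC(=O)c2c(O)c(OC)c(OC)c(OC)c2O1 | intermediate
14 | (2S)-5-hydroxy-2-(2-hydroxy-6-methoxyphenyl)-6,7,8-trimethoxy-2,3-dihydro-4H-chromen-4-one | COc1cccc(O)c1[C@@H]1CC(=O)c2c(O)c(OC)c(OC)c(OC)c2O1 | target

Total step count: 8. Longest linear sequence: 6 steps (1, 2, 5, 6, 7, 8; the ring B branch 3, 4, 5, 6, 7, 8 is equally long).

Steps most likely to fail

Step 6. E/Z isomerisation and dimerisation of the cinnamate, escape of the radical pair from the solvent cage, and photocleavage of the benzyl ether may outrun the acyl shift. The fallback sets out from 5 and 7 and comes back at 12. Diol 5 would be C-acetylated at its only free ring carbon with AcOH in BF3·OEt2 at 80 °C to give 1-(2,6-dihydroxy-3,4,5-trimethoxyphenyl)ethan-1-one F1. Claisen–Schmidt condensation of this ketone with aldehyde 7 (KOH, EtOH/H2O, rt) should give chalcone 11, which would be closed to 12 with NaOAc in refluxing EtOH.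

Step 7. Hydride transfer to the hydrogen-bonded, electron-rich C4 carbonyl may be slow, and the 2,6-disubstituted ring B may weaken the rate difference between the enantiomers. The fallback sets out from 12 and comes back at 13. Racemic 12 would be separated by preparative chromatography on a chiral stationary phase (amylose tris(3,5-dimethylphenylcarbamate), supercritical CO2/iPrOH), and the 2S enantiomer identified by circular dichroism. This makes no new compound, F0.

Step 2. The second C–O coupling may stall on the electron-rich bromophenoxide, and the diolate may degrade oxidatively in hot aqueous base. The fallback sets out from 3 and comes back at 5. Double Miyaura borylation (B2pin2, Pd(dppf)Cl2, KOAc, 1,4-dioxane, 90 °C) would give 2,2'-(4,5,6-trimethoxy-1,3-phenylene)bis(4,4,5,5-tetramethyl-1,3,2-dioxaborolane) F2, which would be oxidised to 5 with H2O2 in THF/pH 7 buffer at 0 °C.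

Further compounds
F1 | step 6 | 1-(2,6-dihydroxy-3,4,5-trimethoxyphenyl)ethan-1-one | CC(=O)c1c(O)c(OC)c(OC)c(OC)c1O
F0 | step 7 | none | none
F2 | step 2 | 2,2'-(4,5,6-trimethoxy-1,3-phenylene)bis(4,4,5,5-tetramethyl-1,3,2-dioxaborolane) | COc1c(B2OC(C)(C)C(C)(C)O2)cc(B2OC(C)(C)C(C)(C)O2)c(OC)c1OC
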